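The rate constants are hidden, so two exponents read from the runs stand in for them. Substrate reads between 1.8% and 4.7% throughout the three runs.

| flask | substrate | partner | second reagent | third reagent | remark | time |
|---|---|---|---|---|---|---|
| Friday's | 0.50 M (fed, over 30 h) | 1.5 equiv | 0.74 equiv | 1 equiv | run made earlier; the fed solution adds 0.20 times the starting volume |  |
| Monday's | 0.50 M (fed, over 30 h) | 1.5 equiv | 1.7 equiv | 1 equiv | run made earlier; the fed solution adds 0.20 times the starting volume |  |
| Wednesday's | 0.50 M (fed, over 30 h) | 1.5 equiv | 1.1 equiv | 0.50 equiv | run made earlier; the fed solution adds 0.20 times the starting volume |  |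
| zeta | 0.50 M | 1.50 equiv | 1.10 equiv | 1.00 equiv | everything together at the start, the whole solution of substrate included, so that from the start the volume is larger by 0.20 times the starting volume | 10 h |
| beta | 0.50 M (fed, over 30 h) | 1.50 equiv | 1.10 equiv | 1.00 equiv | the fed solution adds 0.20 times the starting volume | 30 h |

- Friday's (time / h: target / %, substrate / %): 2.00: 0, 2.1; 4.00: 0.3, 2.4; 6.00: 0.2, 2.8; 12.0: 1.6, 3.0; 25.0: 7.9, 4.7
- Monday's (time / h: target / %, substrate / %): 2.00: 0, 2.6; 6.00: 0.4, 2.8; 12.0: 2.3, 3.1; 15.0: 4.0, 3.2; 25.0: 13.6, 4.4
- Wednesday's (time / h: target / %, substrate / %): 2.00: 0.5, 1.8; 6.00: 0, 2.3; 12.0: 1.3, 2.7; 15.0: 1.7, 3.6; 25.0: 5.9, 4.6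

(readings scatter by 0.3 percentage points)

* the flask that ends with the higher amount of target, in percent of the substrate charged, or "neither" when 2 percentage points or less lies between them (zeta / beta / neither)
* final target, as a percentage of the substrate charged, in zeta
* final target, as a percentage of the substrate charged, in beta

- charges are per starting volume, the dose included; the dosed solution carries all of it
- percentages count the whole charge, also what has not yet gone in

In Monday's run target reads 4.0% at 15.0 h and 13.6% at 25.0 h, so between these two readings it grows as time to the power 2.40. Taking all the runs to share that power, target and its rate of formation change by the same factor at a given hour. From Friday's run to Monday's, a factor 2.30 in second reagent brings a factor 1.72 in rate. These readings give n = 0.653, the order in second reagent: the power to which a change in second reagent passes into the rate of target formation. It is less than one, so the rate answers to second reagent less than in proportion, and control of the rate may be changing hands near these charges. Wednesday's run, with third reagent at 0.50 equiv, reads a factor 0.576 against Friday's run once second reagent is allowed for, but beta holds 1.00 equiv.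

My own reckoning for beta starts from Friday's run. Second reagent raises the rate by 1.30, and the later hour raises target by 1.55, which gives 15.8%. If target answers in proportion to what has gone in, the all-at-once curve is the feed time times the slope of the fed curve. This estimate then puts zeta at 8.19% at 10 h, less than the estimate for beta.

The forecast gave 9% for zeta and 16% for beta, with the words “Beta should end higher, though this is an extrapolation.”

Zeta ends at 6.11% and beta at 15.1%, so beta ends higher.

    intermediate A → decomposed reagent (k = 2.70 × 10⁻⁶ s⁻¹)
    third reagent + intermediate B → target (k = 1.90 × 10⁻⁵ L mol⁻¹ s⁻¹)
    substrate + partner → intermediate A (k = 5.70 × 10⁻⁴ L mol⁻¹ s⁻¹)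
    2 substrate → self-condensation product (k = 1.00 × 10⁻⁴ L mol⁻¹ s⁻¹)
    second reagent + intermediate A → intermediate B (k = 6.60 × 10⁻⁵ L mol⁻¹ s⁻¹)

With second reagent at 2.80 equiv and all else as in beta, the neighbour of beta should reach 27.8% at order n, but it ends at 21.9%, less than that. The order between beta and this neighbour is 0.397, lower than the order read from the runs. Beta ends with 33.6% of intermediate A and 37.9% of intermediate B. The neighbour ends with 13.3% of intermediate A and 54.6% of intermediate B.

The runs were generated by integration for an exercise; noise was put on by code.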